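**Plan**
- Retrosynthesis cuts first the aryl–carbonyl bond at C5 of the dihydrobenzofuran (aryl Grignard plus a β-silyloxy Weinreb amide), then, inside the dihydrobenzofuran, the O1–C2 bond and the tertiary C–OH bond.
- Enabling feature: the fragment O1–C2(S)–C3 with its 2-hydroxypropan-2-yl group on C2 is a constitutional isomer of a 2,2-dimethylchroman-3-ol, the ring type already present in the other half. Moving O1 from the CMe2 carbon to the carbinol carbon interconverts the two.
- Forward, ring order in the first fragment: pyranone ring (resorcinol plus 3-methylbut-2-enoic acid), chromene, oxirane (Jacobsen epoxidation), chroman-3-ol, iodination, then contraction of the pyran to the dihydrofuran.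
- The second fragment keeps the purchased chroman ring: acetylation, Claisen homologation, asymmetric transfer hydrogenation, Weinreb amide, silylation.
- The chain is joined by iodine–magnesium exchange and acylation; buffered fluoride then removes both silyl groups.
- Stereochemistry: C2 (S) comes from the 3R carbinol set by the (R,R)-Jacobsen epoxidation and inverted once in the ring contraction; the carbinol (S) comes from the (S,S)-TsDPEN ruthenium transfer hydrogenation.

Key step: step 8

Assumption: the (R,R)-(salen)MnCl catalyst is taken to give the 3R,4R epoxide of a 2,2-dimethylchromene, and the (S,S)-TsDPEN ruthenium catalyst the S benzylic alcohol, as with the parent substrates; 2,2-dimethylchroman is taken as purchasable.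

**Step 1**
Reactants: 1 resorcinol; 2 3-methylbut-2-enoic acid
Product: 3 7-hydroxy-2,2-dimethylchroman-4-one
Conditions: P2O5, MeSO3H, 70 °C
Reagents that add atoms: none
Why: Friedel–Crafts acylation of resorcinol para to one hydroxyl, followed by intramolecular oxa-Michael addition of the ortho hydroxyl to the enone, is the standard entry to this chromanone and should favour the 7-hydroxy isomer.

**Step 2**
Reactants: 3 7-hydroxy-2,2-dimethylchroman-4-one
Product: 4 2,2-dimethyl-7-(triisopropylsilyloxy)chroman-4-one
Conditions: TIPSCl, imidazole, DMF, rt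
Reagents that add atoms: chlorotriisopropylsilane, CC(C)[Si](Cl)(C(C)C)C(C)C
Why: Standard phenol silylation; the bulky aryl silyl ether should tolerate hydride, hypochlorite, triflation and Grignard chemistry and leave with fluoride at the end.

**Step 3**
Reactants: 4 2,2-dimethyl-7-(triisopropylsilyloxy)chroman-4-one
Product: 5 2,2-dimethyl-7-(triisopropylsilyloxy)chroman-4-ol (racemic)
Conditions: NaBH4, MeOH–THF, 0 °C
Reagents that add atoms: none
Why: Borohydride reduction of the aryl ketone; the new centre is lost in the next step, so no control is needed.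

**Step 4**
Reactants: 5 2,2-dimethyl-7-(triisopropylsilyloxy)chroman-4-ol
Product: 6 2,2-dimethyl-7-(triisopropylsilyloxy)-2H-chromene
Conditions: TsOH·H2O (cat.), toluene, 60 °C, short contact time
Reagents that add atoms: none
Why: Acid-catalysed E1 dehydration through a benzylic cation stabilised by the para silyloxy group and the ring oxygen, the classical route to 7-oxygenated 2,2-dimethylchromenes.

**Step 5**
Reactants: 6 2,2-dimethyl-7-(triisopropylsilyloxy)-2H-chromene
Product: 7 (3R,4R)-3,4-epoxy-2,2-dimethyl-7-(triisopropylsilyloxy)chroman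
Conditions: (R,R)-Jacobsen catalyst [(R,R)-(salen)MnCl, salen = N,N'-bis(3,5-di-tert-butylsalicylidene)-trans-cyclohexane-1,2-diamine dianion] (4 mol%), 4-phenylpyridine N-oxide (0.2 equiv), aq. NaOCl (pH 11.3), CH2Cl2, 0 °C; cold basic work-up, no silica
Reagents that add atoms: sodium hypochlorite, [Na+].[O-]Cl
Why: Jacobsen epoxidation, for which cis-disubstituted 2,2-dimethylchromenes are the best substrate class; the (R,R) ligand should direct oxygen transfer to the face that gives the 3R,4R epoxide, which fixes C3.

**Step 6**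
Reactants: 7 (3R,4R)-3,4-epoxy-2,2-dimethyl-7-(triisopropylsilyloxy)chroman
Product: 8 (3R)-2,2-dimethyl-7-(triisopropylsilyloxy)chroman-3-ol
Conditions: LiAlH4, THF, −20 → 0 °C (crude 7 used at once)
Reagents that add atoms: none
Why: SN2 hydride opening of the epoxide at the benzylic C4, which is activated and not flanked by the quaternary C2, leaves the C3–O bond untouched, so the 3R configuration is retained.

**Step 7**
Reactants: 8 (3R)-2,2-dimethyl-7-(triisopropylsilyloxy)chroman-3-ol
Product: 9 (3R)-6-iodo-2,2-dimethyl-7-(triisopropylsilyloxy)chroman-3-ol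
Conditions: N-iodosuccinimide, CF3CO2H (cat.), MeCN, 0 °C
Reagents that add atoms: N-iodosuccinimide, O=C1CCC(=O)N1I
Why: Electrophilic aromatic iodination should go to C6, para to the ring oxygen and ortho to the silyloxy group, because C8 lies between two oxygen substituents and is shielded by the triisopropylsilyl group; iodine is chosen over bromine so that the later halogen–magnesium exchange is fast on this electron-rich ring.

**Step 8**
Reactants: 9 (3R)-6-iodo-2,2-dimethyl-7-(triisopropylsilyloxy)chroman-3-ol
Product: 12 2-[(2S)-5-iodo-6-(triisopropylsilyloxy)-2,3-dihydro-1-benzofuran-2-yl]propan-2-ol, via C3 triflate 10 (not isolated), via aryloxiranium triflate 11 (not isolated)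
Conditions: Tf2O (1.1 equiv), 2,6-di-tert-butyl-4-methylpyridine (2.5 equiv), CH2Cl2, −78 °C; then THF–H2O (pH 7 phosphate buffer), −40 → 0 °C
Reagents that add atoms: water, O
Why: The alcohol is triflated cold to give 10; the ring oxygen O1, whose bond to C2 is antiperiplanar to an equatorial C3–OTf bond, displaces triflate from the rear to give the bicyclic aryloxiranium ion 11, and water opens 11 at the gem-dimethyl carbon with cleavage of the old O1–CMe2 bond. This is the neighbouring-oxygen ring contraction known for activated 2,2-dimethylchroman-3-ols, ended here by hydration as in a buffered sulfonate solvolysis. The O1–C3 bond formation is a 3-exo-tet closure of the oxirane which, counted through the arene, is also the 5-exo-tet closure of the dihydrofuran ring that remains once the three-membered ring is cut at the tertiary carbon. Participation is strictly anti, so C3 is inverted once and the 3R carbinol from the Jacobsen epoxidation becomes C2 of S configuration; the attack of water is on the achiral CMe2 carbon and does not touch it. The step needs capture at the tertiary carbon and not return to C3 (which would only regenerate the 3R chromanol by double inversion), proton loss to the isopropenyl compound, or aryl participation from C4a. The two methyl groups concentrate the positive charge on the former C2, water is supplied cold and in large excess, and the hindered pyridine keeps the medium neutral so that the aryl silyl ether and the new tertiary alcohol survive.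

**Step 9**
Reactants: 13 2,2-dimethylchroman
Product: 14 1-(2,2-dimethylchroman-6-yl)ethan-1-one
Conditions: AcCl, AlCl3, CH2Cl2, −10 → 0 °C
Reagents that add atoms: acetyl chloride, CC(=O)Cl
Why: Friedel–Crafts acylation should occur para to the ring oxygen, at C6.

**Step 10**
Reactants: 14 1-(2,2-dimethylchroman-6-yl)ethan-1-one
Product: 15 ethyl 3-(2,2-dimethylchroman-6-yl)-3-oxopropanoate
Conditions: NaH, (EtO)2CO, THF, reflux; then aq. HCl
Reagents that add atoms: diethyl carbonate, CCOC(=O)OCC
Why: Claisen-type C-acylation of the methyl ketone enolate with diethyl carbonate, driven by formation of the stabilised β-keto ester enolate.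

**Step 11**
Reactants: 15 ethyl 3-(2,2-dimethylchroman-6-yl)-3-oxopropanoate
Product: 16 ethyl (3S)-3-(2,2-dimethylchroman-6-yl)-3-hydroxypropanoate
Conditions: RuCl(p-cymene)[(S,S)-TsDPEN] (1 mol%), HCO2H–Et3N (5:2), DMF, 40 °C
Reagents that add atoms: none
Why: Noyori–Ikariya asymmetric transfer hydrogenation of an aryl ketone; the (S,S) catalyst should deliver hydride to the face that gives the S benzylic alcohol, as with acetophenone, since aryl outranks the CH2 group in both cases.

**Step 12**
Reactants: 16 ethyl (3S)-3-(2,2-dimethylchroman-6-yl)-3-hydroxypropanoate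
Product: 17 (3S)-3-(2,2-dimethylchroman-6-yl)-3-hydroxy-N-methoxy-N-methylpropanamide
Conditions: MeNHOMe·HCl, iPrMgCl, THF, −20 → 0 °C
Reagents that add atoms: N,O-dimethylhydroxylamine hydrochloride, CNOC.Cl
Why: Weinreb amide formation by aminolysis of the ester with the magnesium amide, a standard operation on β-hydroxy esters that does not disturb the carbinol centre at low temperature.

**Step 13**
Reactants: 17 (3S)-3-(2,2-dimethylchroman-6-yl)-3-hydroxy-N-methoxy-N-methylpropanamide
Product: 18 (3S)-3-(2,2-dimethylchroman-6-yl)-N-methoxy-N-methyl-3-(triethylsilyloxy)propanamide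
Conditions: Et3SiCl, imidazole, DMF, 0 °C → rt
Reagents that add atoms: chlorotriethylsilane, CC[Si](Cl)(CC)CC
Why: Silylation of the secondary benzylic alcohol; the triethylsilyl ether withstands the Grignard reagent yet leaves under the mildest fluoride conditions.

**Step 14**
Reactants: 12 2-[(2S)-5-iodo-6-(triisopropylsilyloxy)-2,3-dihydro-1-benzofuran-2-yl]propan-2-ol; 18 (3S)-3-(2,2-dimethylchroman-6-yl)-N-methoxy-N-methyl-3-(triethylsilyloxy)propanamide
Product: 20 (3S)-3-(2,2-dimethylchroman-6-yl)-1-[(2S)-2-(2-hydroxypropan-2-yl)-6-(triisopropylsilyloxy)-2,3-dihydro-1-benzofuran-5-yl]-3-(triethylsilyloxy)propan-1-one, via arylmagnesium chloride 19 (not isolated)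
Conditions: 12, iPrMgCl·LiCl (2.05 equiv), THF, −20 → 0 °C; then 18, 0 °C → rt; aq. NH4Cl
Reagents that add atoms: none
Why: The first equivalent of the turbo-Grignard reagent deprotonates the tertiary alcohol and the second performs iodine–magnesium exchange on the aryl iodide; acylation of 19 by the Weinreb amide stops at the ketone because the chelated tetrahedral adduct survives until work-up, and no stereocentre is involved.

**Step 15**
Reactants: 20 the bis-silylated ketone
Product: 21 (3S)-3-(2,2-dimethylchroman-6-yl)-3-hydroxy-1-[(2S)-6-hydroxy-2-(2-hydroxypropan-2-yl)-2,3-dihydro-1-benzofuran-5-yl]propan-1-one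
Conditions: Bu4NF, AcOH (1:1), THF, 0 °C → rt
Reagents that add atoms: none
Why: Fluoride-mediated desilylation should remove the aryl triisopropylsilyl ether (activated by the ortho ketone) and the triethylsilyl ether, while the acetic acid buffer suppresses E1cB loss of the β-oxygen and retro-aldol cleavage of the β-hydroxy ketone.

**Compound list**
1 | resorcinol | Oc1cccc(O)c1 | starting material
2 | 3-methylbut-2-enoic acid | CC(C)=CC(=O)O | starting material
3 | 7-hydroxy-2,2-dimethylchroman-4-one | CC1(C)CC(=O)c2ccc(O)cc2O1 | intermediate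
4 | 2,2-dimethyl-7-(triisopropylsilyloxy)chroman-4-one | CC1(C)CC(=O)c2ccc(O[Si](C(C)C)(C(C)C)C(C)C)cc2O1 | intermediate
5 | 2,2-dimethyl-7-(triisopropylsilyloxy)chroman-4-ol (racemic) | CC1(C)CC(O)c2ccc(O[Si](C(C)C)(C(C)C)C(C)C)cc2O1 | intermediate
6 | 2,2-dimethyl-7-(triisopropylsilyloxy)-2H-chromene | CC1(C)C=Cc2ccc(O[Si](C(C)C)(C(C)C)C(C)C)cc2O1 | intermediate
7 | (3R,4R)-3,4-epoxy-2,2-dimethyl-7-(triisopropylsilyloxy)chroman | CC1(C)Oc2cc(O[Si](C(C)C)(C(C)C)C(C)C)ccc2[C@H]2O[C@@H]12 | intermediate
8 | (3R)-2,2-dimethyl-7-(triisopropylsilyloxy)chroman-3-ol | CC1(C)Oc2cc(O[Si](C(C)C)(C(C)C)C(C)C)ccc2C[C@H]1O | intermediate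
9 | (3R)-6-iodo-2,2-dimethyl-7-(triisopropylsilyloxy)chroman-3-ol | CC1(C)Oc2cc(O[Si](C(C)C)(C(C)C)C(C)C)c(I)cc2C[C@H]1O | intermediate
10 | (3R)-6-iodo-2,2-dimethyl-7-(triisopropylsilyloxy)chroman-3-yl trifluoromethanesulfonate | CC1(C)Oc2cc(O[Si](C(C)C)(C(C)C)C(C)C)c(I)cc2C[C@H]1OS(=O)(=O)C(F)(F)F | intermediate (not isolated)
11 | bicyclic aryloxiranium triflate in which O1 bridges the CMe2 carbon and the former C3 (S) | CC1(C)[C@@H]2Cc3cc(I)c(O[Si](C(C)C)(C(C)C)C(C)C)cc3[O+]12.[O-]S(=O)(=O)C(F)(F)F | intermediate (not isolated)
12 | 2-[(2S)-5-iodo-6-(triisopropylsilyloxy)-2,3-dihydro-1-benzofuran-2-yl]propan-2-ol | Ic1cc2c(cc1O[Si](C(C)C)(C(C)C)C(C)C)O[C@H](C(C)(C)O)C2 | intermediate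
13 | 2,2-dimethylchroman | CC1(C)CCc2ccccc2O1 | starting material
14 | 1-(2,2-dimethylchroman-6-yl)ethan-1-one | CC(=O)c1ccc2OC(C)(C)CCc2c1 | intermediate
15 | ethyl 3-(2,2-dimethylchroman-6-yl)-3-oxopropanoate | CCOC(=O)CC(=O)c1ccc2OC(C)(C)CCc2c1 | intermediate
16 | ethyl (3S)-3-(2,2-dimethylchroman-6-yl)-3-hydroxypropanoate | CCOC(=O)C[C@H](O)c1ccc2OC(C)(C)CCc2c1 | intermediate
17 | (3S)-3-(2,2-dimethylchroman-6-yl)-3-hydroxy-N-methoxy-N-methylpropanamide | CON(C)C(=O)C[C@H](O)c1ccc2OC(C)(C)CCc2c1 | intermediate
18 | (3S)-3-(2,2-dimethylchroman-6-yl)-N-methoxy-N-methyl-3-(triethylsilyloxy)propanamide | CON(C)C(=O)C[C@H](O[Si](CC)(CC)CC)c1ccc2OC(C)(C)CCc2c1 | intermediate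
19 | chloromagnesium alkoxide of [(2S)-2-(2-hydroxypropan-2-yl)-6-(triisopropylsilyloxy)-2,3-dihydro-1-benzofuran-5-yl]magnesium chloride | Cl[Mg]c1cc2c(cc1O[Si](C(C)C)(C(C)C)C(C)C)O[C@H](C(C)(C)O[Mg]Cl)C2 | intermediate (not isolated)
20 | (3S)-3-(2,2-dimethylchroman-6-yl)-1-[(2S)-2-(2-hydroxypropan-2-yl)-6-(triisopropylsilyloxy)-2,3-dihydro-1-benzofuran-5-yl]-3-(triethylsilyloxy)propan-1-one | CC1(C)CCc2cc([C@@H](O[Si](CC)(CC)CC)CC(=O)c3cc4c(cc3O[Si](C(C)C)(C(C)C)C(C)C)O[C@H](C(C)(C)O)C4)ccc2O1 | intermediate
21 | (3S)-3-(2,2-dimethylchroman-6-yl)-3-hydroxy-1-[(2S)-6-hydroxy-2-(2-hydroxypropan-2-yl)-2,3-dihydro-1-benzofuran-5-yl]propan-1-one | CC1(C)CCc2cc([C@@H](O)CC(=O)c3cc4c(cc3O)O[C@H](C(C)(C)O)C4)ccc2O1 | target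

**Step count and risks**
Total: 15 steps. Longest linear sequence: 10 steps (steps 1–8, 14, 15).

Step 8. Proton loss from a methyl group of the oxiranium ion, or return of triflate, may outrun capture by water, so that the tertiary alcohol is not formed directly. The fallback sets out from 9 and makes the elimination the intended outcome: the triflate is formed as before and warmed without water, so that the ring contraction ends in (2S)-5-iodo-2-(prop-1-en-2-yl)-6-(triisopropylsilyloxy)-2,3-dihydro-1-benzofuran F1. Mukaiyama hydration of the 1,1-disubstituted alkene (Co(acac)2, PhSiH3, O2, THF, rt) should then place the hydroxyl on the tertiary carbon without touching C2, and the route is rejoined at 12.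

Step 5. The epoxide carries a para silyloxy group and an ortho ring oxygen on the benzylic carbon, so ionisation at C4 during the oxidation or the handling may lead to ring opening or rearrangement, and the enantioselectivity may fall short. The fallback sets out from 6 and avoids an epoxide altogether. Hydroboration–oxidation (BH3·SMe2, THF; then NaBO3·4H2O) should give racemic 2,2-dimethyl-7-(triisopropylsilyloxy)chroman-3-ol F2. Dess–Martin oxidation gives 2,2-dimethyl-7-(triisopropylsilyloxy)chroman-3-one F3. Corey–Bakshi–Shibata reduction with the (S)-methyl oxazaborolidine and BH3·SMe2, in which the quaternary C2 acts as the large group, should deliver the 3R alcohol, and the route is rejoined at 8.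

Step 14. Addition of the aryl Grignard reagent, hindered by the ortho triisopropylsilyloxy group, to the amide may be slow, and deprotonation of the amide at its α-carbon may compete. The fallback sets out from 18 and 12 and uses a more electrophilic partner. Reduction of 18 with i-Bu2AlH (THF, −78 °C) gives (3S)-3-(2,2-dimethylchroman-6-yl)-3-(triethylsilyloxy)propanal F4. Addition of 19, generated from 12 as before, gives (3S)-3-(2,2-dimethylchroman-6-yl)-1-[(2S)-2-(2-hydroxypropan-2-yl)-6-(triisopropylsilyloxy)-2,3-dihydro-1-benzofuran-5-yl]-3-(triethylsilyloxy)propan-1-ol F5 as a mixture of epimers at C1. Dess–Martin oxidation of the secondary benzylic alcohol (NaHCO3 buffer), which leaves the tertiary alcohol alone, rejoins the route at 20.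

**Further compounds**
F1 | step 8 | (2S)-5-iodo-2-(prop-1-en-2-yl)-6-(triisopropylsilyloxy)-2,3-dihydro-1-benzofuran | Ic1cc2c(cc1O[Si](C(C)C)(C(C)C)C(C)C)O[C@H](C(C)=C)C2
F2 | step 5 | 2,2-dimethyl-7-(triisopropylsilyloxy)chroman-3-ol (racemic) | CC1(C)Oc2cc(O[Si](C(C)C)(C(C)C)C(C)C)ccc2CC1O
F3 | step 5 | 2,2-dimethyl-7-(triisopropylsilyloxy)chroman-3-one | CC1(C)Oc2cc(O[Si](C(C)C)(C(C)C)C(C)C)ccc2CC1=O
F4 | step 14 | (3S)-3-(2,2-dimethylchroman-6-yl)-3-(triethylsilyloxy)propanal | O=CC[C@H](O[Si](CC)(CC)CC)c1ccc2OC(C)(C)CCc2c1
F5 | step 14 | (3S)-3-(2,2-dimethylchroman-6-yl)-1-[(2S)-2-(2-hydroxypropan-2-yl)-6-(triisopropylsilyloxy)-2,3-dihydro-1-benzofuran-5-yl]-3-(triethylsilyloxy)propan-1-ol (C1 epimers) | CC1(C)CCc2cc([C@@H](O[Si](CC)(CC)CC)CC(O)c3cc4c(cc3O[Si](C(C)C)(C(C)C)C(C)C)O[C@H](C(C)(C)O)C4)ccc2O1
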